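**Strategy.** Everything rests on making ring B (C-1, C-2, C-3, C-4, C-4a, C-8a of the octahydronaphthalene) by one-carbon enlargement of a cyclopentanone that already holds the vicinal C-1/C-2 stereocentres. The key step exploits the quaternary C-1 beside the ring-fusion CH (C-8a) and the sp2 C-4a: in a β-oxido carbenoid 1,2-shift the quaternary carbon migrates to the new carbon C-8a, which already carries the C-8/C-7/C-6/C-5 chain of ring A. One operation gives ring B, inserts C-8a between C-1 and the C-4a carbonyl, and forms the regiodefined enolate whose protonation sets C-8a. The precursor is a 1-(1,1-dibromoalkyl)cyclopentanol.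

Key step: step 4

Remark: locants C-1 to C-8a are those of the octahydronaphthalene unit in the name of 17 (C-1 quaternary, C-2 CHCH3, C-4=C-4a, C-5 C(CH3)2, C-6 CHOH, C-8a ring-fusion CH); 1, 4, 16 and all reagents are assumed to be commercial, and the ligand enantiomer in step 1 is the one that gives the (3S) adduct.

**Step 1**
Reactants: 1 2-methylcyclopent-2-en-1-one
Product: 3 (2S,3S)-2-[(benzyloxy)methyl]-2,3-dimethylcyclopentan-1-one, via bromomagnesium enolate 2 (not isolated)
Conditions: MeMgBr, Cu(OTf)2 (3 mol %), chiral hydroxyalkyl imidazolinium salt (N-heterocyclic carbene precursor, 4 mol %), Et2O, −30 °C; then BnOCH2Cl, THF, −30 → 0 °C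
Reagents that add atoms: methylmagnesium bromide C[Mg]Br; benzyl chloromethyl ether ClCOCc1ccccc1
Why: Copper-catalysed asymmetric conjugate addition should set the methyl-bearing carbon (S) under ligand control, and the tetrasubstituted magnesium enolate should be C-alkylated anti to that new methyl group, so that the quaternary carbon forms with CH2OBn trans to the 3-methyl group (tandem conjugate addition–enolate alkylation).

**Step 2**
Reactants: 4 2-(2-bromoethyl)-2-methyl-1,3-dioxolane
Product: 5 2-(3,3-dibromopropyl)-2-methyl-1,3-dioxolane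
Conditions: CH2Br2, LiN(iPr)2, THF/HMPA, −100 → −70 °C
Reagents that add atoms: dibromomethane BrCBr
Why: Dibromomethyllithium formed in the flask should displace the primary bromide (SN2 alkylation of a carbenoid anion) and give the 1,1-dibromoalkane with the ketal intact.

**Step 3**
Reactants: 3 (2S,3S)-2-[(benzyloxy)methyl]-2,3-dimethylcyclopentan-1-one, 5 2-(3,3-dibromopropyl)-2-methyl-1,3-dioxolane
Product: 7 (2S,3S)-2-[(benzyloxy)methyl]-1-[1,1-dibromo-3-(2-methyl-1,3-dioxolan-2-yl)propyl]-2,3-dimethylcyclopentan-1-ol (both epimers at the carbinol carbon), via lithiated dibromide 6 (not isolated)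
Conditions: 5, LiN(iPr)2, THF/Et2O, −105 °C; then 3, −105 → −78 °C; AcOH
Reagents that add atoms: none
Why: Deprotonation of the gem-dibromide gives an α,α-dibromoalkyllithium that should add to the ketone carbonyl faster than it enolises it (1,2-addition of a carbenoid anion); the configuration of the new carbinol carbon does not matter because this carbon becomes sp2 in step 4.

**Step 4**
Reactants: 7 (2S,3S)-2-[(benzyloxy)methyl]-1-[1,1-dibromo-3-(2-methyl-1,3-dioxolan-2-yl)propyl]-2,3-dimethylcyclopentan-1-ol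
Product: 10 (2S,3R,4S)-3-[(benzyloxy)methyl]-3,4-dimethyl-2-[2-(2-methyl-1,3-dioxolan-2-yl)ethyl]cyclohexan-1-one, via dilithio β-oxido carbenoid 8 (not isolated), via lithium enolate 9 (not isolated)
Conditions: nBuLi (2.2 equiv), THF, −100 → −20 °C; then AcOH, THF, −78 °C
Reagents that add atoms: none
Why: The first equivalent of nBuLi deprotonates the carbinol and the second exchanges one bromine for lithium; the resulting β-oxido carbenoid 8 undergoes an alkoxide-driven 1,2-shift of a ring carbon to the carbenoid carbon with loss of LiBr (β-oxido carbenoid ring enlargement, the carbenoid counterpart of the Tiffeneau–Demjanov and semipinacol rearrangements). No ring is closed by cyclisation: the five-membered ring grows into ring B by the 1,2-shift, which inserts C-8a between the former carbonyl carbon C-4a and C-1. The step needs migration of the quaternary C-1 and not of the ring CH2 (C-4), and the higher migratory aptitude of the fully substituted carbon toward the electron-poor carbenoid centre should secure this; C-1 migrates with retention, so the C-1/C-2 stereocentres are carried over unchanged. The shift gives enolate 9 with its double bond fixed between C-4a and C-8a, a regiochemistry that enolisation of the six-membered ketone could not give. Protonation of 9 should occur axially on the face anti to the pseudoaxial C-1 methyl group (the other face is shielded by that methyl group or, in the alternative half-chair, by the axial C-2 methyl group), which places H-8a cis to CH2OBn (2S in 10); the equatorial side chain is also the thermodynamically preferred arrangement.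

**Step 5**
Reactants: 10 (2S,3R,4S)-3-[(benzyloxy)methyl]-3,4-dimethyl-2-[2-(2-methyl-1,3-dioxolan-2-yl)ethyl]cyclohexan-1-one
Product: 12 (4aR,5R,6S)-5-[(benzyloxy)methyl]-5,6-dimethyl-4,4a,5,6,7,8-hexahydronaphthalen-2(3H)-one, via diketone 11 (not isolated)
Conditions: 1 M HCl, THF, 25 °C; then KOH, MeOH, 25 → 45 °C
Reagents that add atoms: water O
Why: Ketal hydrolysis frees the methyl ketone, whose enolate should add to the ring carbonyl and dehydrate to the conjugated enone (intramolecular aldol condensation, the closing half of a Robinson annulation), which forms ring A while C-8a keeps its configuration.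

**Step 6**
Reactants: 12 (4aR,5R,6S)-5-[(benzyloxy)methyl]-5,6-dimethyl-4,4a,5,6,7,8-hexahydronaphthalen-2(3H)-one
Product: 13 (4aR,5R,6S)-5-[(benzyloxy)methyl]-1,1,5,6-tetramethyl-3,4,4a,5,6,7-hexahydronaphthalen-2(1H)-one
Conditions: KOtBu (3 equiv), tBuOH/THF, 25 °C; MeI (excess)
Reagents that add atoms: iodomethane CI
Why: The heteroannular dienolate should be methylated twice at the α-carbon (C-5), which moves the double bond out of conjugation into ring B as the C-4=C-4a alkene (deconjugative gem-dialkylation of an enone); deprotonation at C-8a is disfavoured by the adjacent quaternary C-1.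

**Step 7**
Reactants: 13 (4aR,5R,6S)-5-[(benzyloxy)methyl]-1,1,5,6-tetramethyl-3,4,4a,5,6,7-hexahydronaphthalen-2(1H)-one
Product: 14 (2S,4aR,5R,6S)-5-[(benzyloxy)methyl]-1,1,5,6-tetramethyl-1,2,3,4,4a,5,6,7-octahydronaphthalen-2-ol
Conditions: (R)-1-methyl-3,3-diphenyltetrahydro-1H,3H-pyrrolo[1,2-c][1,3,2]oxazaborole ((R)-Me-CBS, 0.5 equiv), catecholborane, toluene, −78 °C
Reagents that add atoms: none
Why: Corey–Bakshi–Shibata reduction should deliver hydride under catalyst control, with the quaternary C-5 as the large flank and the C-7 methylene as the small one, to give the (S)-carbinol (hydroxyl cis to the C-1 methyl group), which substrate-controlled hydride reagents would not secure.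

**Step 8**
Reactants: 14 (2S,4aR,5R,6S)-5-[(benzyloxy)methyl]-1,1,5,6-tetramethyl-1,2,3,4,4a,5,6,7-octahydronaphthalen-2-ol
Product: 15 (2S,4aR,5R,6S)-5-(hydroxymethyl)-1,1,5,6-tetramethyl-1,2,3,4,4a,5,6,7-octahydronaphthalen-2-ol
Conditions: Li, NH3(l), THF, −78 °C; NH4Cl
Reagents that add atoms: none
Why: Dissolving-metal cleavage of the benzyl ether (Birch-type debenzylation) should free the primary alcohol while the isolated trisubstituted alkene and all stereocentres stay untouched.

**Step 9**
Reactants: 15 (2S,4aR,5R,6S)-5-(hydroxymethyl)-1,1,5,6-tetramethyl-1,2,3,4,4a,5,6,7-octahydronaphthalen-2-ol, 16 isofraxidin (7-hydroxy-6,8-dimethoxy-2H-chromen-2-one)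
Product: 17 7-{[(1R,2S,6S,8aR)-6-hydroxy-1,2,5,5-tetramethyl-1,2,3,5,6,7,8,8a-octahydronaphthalen-1-yl]methoxy}-6,8-dimethoxy-2H-chromen-2-one (CNP0110107.1)
Conditions: 16 (1.2 equiv), PBu3, 1,1'-(azodicarbonyl)dipiperidine (ADDP), toluene, 0 → 80 °C
Reagents that add atoms: none
Why: Mitsunobu etherification should join the primary neopentyl alcohol to the acidic coumarin phenol, while the secondary alcohol next to the gem-dimethyl carbon is too hindered to be activated; no stereocentre is involved.

**Compound list**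
1 | 2-methylcyclopent-2-en-1-one | CC1=CCCC1=O | starting material
2 | bromomagnesium (3S)-2,3-dimethylcyclopent-1-en-1-olate | CC1=C(O[Mg]Br)CC[C@@H]1C | intermediate (not isolated)
3 | (2S,3S)-2-[(benzyloxy)methyl]-2,3-dimethylcyclopentan-1-one | C(c1ccccc1)OC[C@@]1(C)C(=O)CC[C@@H]1C | intermediate
4 | 2-(2-bromoethyl)-2-methyl-1,3-dioxolane | BrCCC1(C)OCCO1 | starting material
5 | 2-(3,3-dibromopropyl)-2-methyl-1,3-dioxolane | BrC(Br)CCC1(C)OCCO1 | intermediate
6 | 2-(3,3-dibromo-3-lithiopropyl)-2-methyl-1,3-dioxolane | [Li]C(Br)(Br)CCC1(C)OCCO1 | intermediate (not isolated)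
7 | (2S,3S)-2-[(benzyloxy)methyl]-1-[1,1-dibromo-3-(2-methyl-1,3-dioxolan-2-yl)propyl]-2,3-dimethylcyclopentan-1-ol, both C-1 epimers | C(c1ccccc1)OC[C@@]1(C)C(O)(C(Br)(Br)CCC2(C)OCCO2)CC[C@@H]1C | intermediate
8 | lithium alkoxide of 7 with one bromine exchanged for lithium (β-oxido carbenoid) | C(c1ccccc1)OC[C@@]1(C)C(O[Li])(C([Li])(Br)CCC2(C)OCCO2)CC[C@@H]1C | intermediate (not isolated)
9 | lithium (3R,4S)-3-[(benzyloxy)methyl]-3,4-dimethyl-2-[2-(2-methyl-1,3-dioxolan-2-yl)ethyl]cyclohex-1-en-1-olate | C(c1ccccc1)OC[C@@]1(C)C(CCC2(C)OCCO2)=C(O[Li])CC[C@@H]1C | intermediate (not isolated)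
10 | (2S,3R,4S)-3-[(benzyloxy)methyl]-3,4-dimethyl-2-[2-(2-methyl-1,3-dioxolan-2-yl)ethyl]cyclohexan-1-one | C(c1ccccc1)OC[C@@]1(C)[C@H](CCC2(C)OCCO2)C(=O)CC[C@@H]1C | intermediate
11 | (2S,3R,4S)-3-[(benzyloxy)methyl]-3,4-dimethyl-2-(3-oxobutyl)cyclohexan-1-one | C(c1ccccc1)OC[C@@]1(C)[C@H](CCC(C)=O)C(=O)CC[C@@H]1C | intermediate (not isolated)
12 | (4aR,5R,6S)-5-[(benzyloxy)methyl]-5,6-dimethyl-4,4a,5,6,7,8-hexahydronaphthalen-2(3H)-one | C(c1ccccc1)OC[C@@]1(C)[C@@H]2CCC(=O)C=C2CC[C@@H]1C | intermediate
13 | (4aR,5R,6S)-5-[(benzyloxy)methyl]-1,1,5,6-tetramethyl-3,4,4a,5,6,7-hexahydronaphthalen-2(1H)-one | C(c1ccccc1)OC[C@@]1(C)[C@@H]2CCC(=O)C(C)(C)C2=CC[C@@H]1C | intermediate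
14 | (2S,4aR,5R,6S)-5-[(benzyloxy)methyl]-1,1,5,6-tetramethyl-1,2,3,4,4a,5,6,7-octahydronaphthalen-2-ol | C(c1ccccc1)OC[C@@]1(C)[C@@H]2CC[C@H](O)C(C)(C)C2=CC[C@@H]1C | intermediate
15 | (2S,4aR,5R,6S)-5-(hydroxymethyl)-1,1,5,6-tetramethyl-1,2,3,4,4a,5,6,7-octahydronaphthalen-2-ol | OC[C@@]1(C)[C@@H]2CC[C@H](O)C(C)(C)C2=CC[C@@H]1C | intermediate
16 | isofraxidin (7-hydroxy-6,8-dimethoxy-2H-chromen-2-one) | COc1cc2ccc(=O)oc2c(OC)c1O | starting material
17 | 7-{[(1R,2S,6S,8aR)-6-hydroxy-1,2,5,5-tetramethyl-1,2,3,5,6,7,8,8a-octahydronaphthalen-1-yl]methoxy}-6,8-dimethoxy-2H-chromen-2-one | COc1cc2ccc(=O)oc2c(OC)c1OC[C@@]1(C)[C@@H]2CC[C@H](O)C(C)(C)C2=CC[C@@H]1C | target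

**Step count.** Total: 9 steps. Longest linear sequence: 8 steps (steps 1, 3, 4, 5, 6, 7, 8, 9); step 2 prepares the side-chain reagent.

**Steps most likely to fail**

Step 4. The ring carbon CH2 may migrate in place of the quaternary carbon, or the carbenoid may be protonated or lose LiBr by other paths before the shift. The fallback sets out from 3 and uses a thionium-terminated semipinacol shift. Addition of bis(phenylsulfanyl)methyllithium (from bis(phenylsulfanyl)methane and nBuLi, THF, −78 °C) to 3 should give the carbinol (2S,3S)-2-[(benzyloxy)methyl]-1-[bis(phenylsulfanyl)methyl]-2,3-dimethylcyclopentan-1-ol F1. CuOTf (benzene complex) and iPr2NEt in benzene at 50 °C should remove one thiolate and trigger migration of the quaternary carbon to the sulfur-stabilised cation, giving the ring-enlarged (3S,4S)-3-[(benzyloxy)methyl]-3,4-dimethyl-2-(phenylsulfanyl)cyclohexan-1-one F2. Base-catalysed Michael addition of F2 to but-3-en-2-one at the sulfur-bearing carbon should give (3S,4S)-3-[(benzyloxy)methyl]-3,4-dimethyl-2-(3-oxobutyl)-2-(phenylsulfanyl)cyclohexan-1-one F3. Aluminium amalgam in wet THF should remove sulfur, and the enol so formed is protonated on the same face as in step 4. This comes back to the route at diketone 11, which the KOH/MeOH stage of step 5 closes to 12.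

Step 3. The crowded α,α-dibromoalkyllithium may enolise the α-quaternary ketone or decompose before it adds. The fallback sets out from 3 and attaches the ring A chain after the ring enlargement. The smaller dibromomethyllithium (CH2Br2, LiN(iPr)2, THF, −95 °C) should add to 3 to give (2S,3S)-2-[(benzyloxy)methyl]-1-(dibromomethyl)-2,3-dimethylcyclopentan-1-ol F4. nBuLi (2.2 equiv, −95 → −20 °C) should enlarge the ring as in step 4 to lithium (3R,4S)-3-[(benzyloxy)methyl]-3,4-dimethylcyclohex-1-en-1-olate F5. Trapping at −78 °C with 3-(trimethylsilyl)but-3-en-2-one should give the Michael adduct (3R,4S)-3-[(benzyloxy)methyl]-3,4-dimethyl-2-[3-oxo-2-(trimethylsilyl)butyl]cyclohexan-1-one F6. KOH in MeOH should then remove silicon and close the enone (α-silyl vinyl ketone Robinson annulation). Here the carbon electrophile enters on the face that the proton uses in step 4, so C-8a is expected to form mainly with the wrong configuration and would have to be corrected by base equilibration, with separation and recycling of the unwanted epimer. The fallback comes back to the route at 12.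

Step 9. Activation of the congested neopentyl alcohol may be slow, and elimination or reaction at the secondary alcohol may compete. The fallback sets out from 14 and replaces the Mitsunobu reaction by displacement of a triflate. TBSOTf and 2,6-lutidine should give tert-butyl{[(2S,4aR,5R,6S)-5-[(benzyloxy)methyl]-1,1,5,6-tetramethyl-1,2,3,4,4a,5,6,7-octahydronaphthalen-2-yl]oxy}dimethylsilane F7. Li in NH3 should give [(1R,2S,6S,8aR)-6-{[tert-butyl(dimethyl)silyl]oxy}-1,2,5,5-tetramethyl-1,2,3,5,6,7,8,8a-octahydronaphthalen-1-yl]methanol F8. Tf2O and pyridine at −40 °C should give its trifluoromethanesulfonate F9. Cs2CO3 and 16 in DMF should displace the triflate to give the silyl ether of the target, 7-{[(1R,2S,6S,8aR)-6-{[tert-butyl(dimethyl)silyl]oxy}-1,2,5,5-tetramethyl-1,2,3,5,6,7,8,8a-octahydronaphthalen-1-yl]methoxy}-6,8-dimethoxy-2H-chromen-2-one F10. HF·pyridine in THF should then free the alcohol, and the fallback comes back to the route at 17.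

**Further compounds**
F1 | step 4 | (2S,3S)-2-[(benzyloxy)methyl]-1-[bis(phenylsulfanyl)methyl]-2,3-dimethylcyclopentan-1-ol | C(c1ccccc1)OC[C@@]1(C)C(O)(C(Sc2ccccc2)Sc2ccccc2)CC[C@@H]1C
F2 | step 4 | (3S,4S)-3-[(benzyloxy)methyl]-3,4-dimethyl-2-(phenylsulfanyl)cyclohexan-1-one | C(c1ccccc1)OC[C@@]1(C)C(Sc2ccccc2)C(=O)CC[C@@H]1C
F3 | step 4 | (3S,4S)-3-[(benzyloxy)methyl]-3,4-dimethyl-2-(3-oxobutyl)-2-(phenylsulfanyl)cyclohexan-1-one | C(c1ccccc1)OC[C@@]1(C)C(CCC(C)=O)(Sc2ccccc2)C(=O)CC[C@@H]1C
F4 | step 3 | (2S,3S)-2-[(benzyloxy)methyl]-1-(dibromomethyl)-2,3-dimethylcyclopentan-1-ol | C(c1ccccc1)OC[C@@]1(C)C(O)(C(Br)Br)CC[C@@H]1C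
F5 | step 3 | lithium (3R,4S)-3-[(benzyloxy)methyl]-3,4-dimethylcyclohex-1-en-1-olate | C(c1ccccc1)OC[C@@]1(C)C=C(O[Li])CC[C@@H]1C
F6 | step 3 | (3R,4S)-3-[(benzyloxy)methyl]-3,4-dimethyl-2-[3-oxo-2-(trimethylsilyl)butyl]cyclohexan-1-one | C(c1ccccc1)OC[C@@]1(C)C(CC(C(C)=O)[Si](C)(C)C)C(=O)CC[C@@H]1C
F7 | step 9 | tert-butyl{[(2S,4aR,5R,6S)-5-[(benzyloxy)methyl]-1,1,5,6-tetramethyl-1,2,3,4,4a,5,6,7-octahydronaphthalen-2-yl]oxy}dimethylsilane | C(c1ccccc1)OC[C@@]1(C)[C@@H]2CC[C@H](O[Si](C)(C)C(C)(C)C)C(C)(C)C2=CC[C@@H]1C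
F8 | step 9 | [(1R,2S,6S,8aR)-6-{[tert-butyl(dimethyl)silyl]oxy}-1,2,5,5-tetramethyl-1,2,3,5,6,7,8,8a-octahydronaphthalen-1-yl]methanol | OC[C@@]1(C)[C@@H]2CC[C@H](O[Si](C)(C)C(C)(C)C)C(C)(C)C2=CC[C@@H]1C
F9 | step 9 | [(1R,2S,6S,8aR)-6-{[tert-butyl(dimethyl)silyl]oxy}-1,2,5,5-tetramethyl-1,2,3,5,6,7,8,8a-octahydronaphthalen-1-yl]methyl trifluoromethanesulfonate | FC(F)(F)S(=O)(=O)OC[C@@]1(C)[C@@H]2CC[C@H](O[Si](C)(C)C(C)(C)C)C(C)(C)C2=CC[C@@H]1C
F10 | step 9 | 7-{[(1R,2S,6S,8aR)-6-{[tert-butyl(dimethyl)silyl]oxy}-1,2,5,5-tetramethyl-1,2,3,5,6,7,8,8a-octahydronaphthalen-1-yl]methoxy}-6,8-dimethoxy-2H-chromen-2-one | COc1cc2ccc(=O)oc2c(OC)c1OC[C@@]1(C)[C@@H]2CC[C@H](O[Si](C)(C)C(C)(C)C)C(C)(C)C2=CC[C@@H]1C
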